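## Retrosynthetic overview
1. 26 ⇒ (debenzylation; water attack on the β face of C8 in the 8α,9α-epoxide; acylation of O6) ⇒ dauc-8-ene-4β,6α-diol 21 ⇒ (α-face isopropylcerium addition) ⇒ trans-fused 6α-hydroxy C4 ketone 20.
2. 20 ⇒ 11: H5α and O6α arrive together in a syn hydroboration of C5=C6. The C8 ester carbon is reduced to the C8 methyl, and C9–O is exchanged for H through the enol triflate, which leaves the 8-ene.
3. Feature on which the plan rests: in the seven-membered ring (C1, C5, C6, C7, C8, C9, C10), the run C8–C9–C10 with oxygen on its central carbon is a siloxyvinylcarbene. C7–C6–C5–C1 is the diene of a 2-vinylcyclopentene whose ring terminus is the methyl-bearing quaternary fusion carbon C1.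
4. Key disconnection: formal (4+3). C7–C8 forms by cyclopropanation of the vinyl group of 6 with the carbenoid from 9, and C1–C10 forms by divinylcyclopropane rearrangement.
5. Ring order: the five-membered ring is bought with 1; the three-membered ring (C6, C7, C8) is transient; the seven-membered ring forms by its ring expansion; the oxirane is made late and opened.

Key step: step 6

Numbering:
- C1 is the quaternary fusion carbon with the methyl group. C2 and C3 are the cyclopentane CH2 groups. C4 is the isopropyl carbinol carbon. C5 is the fusion CH.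
- C6 is the acyloxy CH. C7 is CH2. C8 is the methyl carbinol. C9 is the secondary carbinol. C10 is the CH2 that closes to C1.
- β is the face of the C1 methyl and α is the other face.
- Bicyclic intermediates are named as hydroazulanes (bicyclo[5.3.0]decanes) with this numbering.

Assumption: the catalyst antipode in step 6 is assigned by carrying over the usual sense of induction of the adamantylglycinate dirhodium catalysts with monosubstituted alkenes through the boat transition state. This assignment points to the S catalyst for (R)-C1. Both antipodes are commercial and would be exchanged if the assignment proved reversed.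

## Route

Step 1
Reactants: 1 3-methylcyclopent-2-en-1-one
Product: 3 2-bromo-3-methylcyclopent-2-en-1-one, via trans-2,3-dibromo-3-methylcyclopentanone 2 (not isolated)
Conditions: Br2, CH2Cl2, 0 °C; then Et3N, 0 °C → rt
Reagents that add atoms: bromine, BrBr
Why: Bromination–dehydrobromination: bromine adds across the enone alkene and the amine removes HBr through the acidic α-hydrogen, which returns the conjugated enone with bromine on the carbon that becomes C5.

Step 2
Reactants: 3 2-bromo-3-methylcyclopent-2-en-1-one
Product: 4 6-bromo-7-methyl-1,4-dioxaspiro[4.4]non-6-ene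
Conditions: HOCH2CH2OH, p-TsOH·H2O (cat.), benzene, reflux (Dean–Stark)
Reagents that add atoms: ethylene glycol, OCCO
Why: Acid-catalysed ketalisation with azeotropic water removal masks C4, and the vinylic bromine keeps the double bond from migrating out of the C5=C1 position.

Step 3
Reactants: 4 6-bromo-7-methyl-1,4-dioxaspiro[4.4]non-6-ene; 5 vinylboronic acid pinacol ester
Product: 6 7-methyl-6-vinyl-1,4-dioxaspiro[4.4]non-6-ene
Conditions: Pd(dppf)Cl2 (3 mol %), K2CO3, 1,4-dioxane/H2O, 85 °C
Reagents that add atoms: none
Why: Suzuki–Miyaura coupling of the alkenyl bromide with the vinylboronate attaches C6–C7 under basic conditions that the ketal tolerates.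

Step 4
Reactants: 7 methyl acetoacetate
Product: 8 methyl 2-diazo-3-oxobutanoate
Conditions: p-ABSA, Et3N, MeCN, 0 °C → rt
Reagents that add atoms: 4-acetamidobenzenesulfonyl azide, CC(=O)Nc1ccc(cc1)S(=O)(=O)N=[N+]=[N-]
Why: Regitz diazo transfer onto the doubly activated methylene of the β-keto ester.

Step 5
Reactants: 8 methyl 2-diazo-3-oxobutanoate
Product: 9 methyl 3-(tert-butyldimethylsilyloxy)-2-diazobut-3-enoate
Conditions: TBSOTf, Et3N, CH2Cl2, 0 °C
Reagents that add atoms: tert-butyldimethylsilyl triflate, CC(C)(C)[Si](C)(C)OS(=O)(=O)C(F)(F)F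
Why: Soft enolisation (silyl triflate plus amine) of the acetyl group, the only enolisable site, gives the silyl enol ether without loss of the diazo group.

Step 6
Reactants: 6 7-methyl-6-vinyl-1,4-dioxaspiro[4.4]non-6-ene; 9 methyl 3-(tert-butyldimethylsilyloxy)-2-diazobut-3-enoate
Product: 11 methyl (1R)-4,4-ethylenedioxy-1-methyl-9-(tert-butyldimethylsilyloxy)hydroazula-5,8-diene-8-carboxylate, via cis-divinylcyclopropane 10 (not isolated)
Conditions: Rh2(S-PTAD)4 (1 mol %), 9 added over 2 h, hexanes, rt; then reflux
Reagents that add atoms: none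
Why: The dirhodium catalyst expels N2 from 9 to give a donor/acceptor siloxyvinylcarbenoid, which cyclopropanates the monosubstituted C6=C7 vinyl group of 6 in a concerted asynchronous step with the siloxyvinyl donor cis to the cyclopentenyl group (10), and 10 then undergoes a [3,3] divinylcyclopropane (Cope) rearrangement that breaks C6–C8 and joins C10 to C1. The closest known reaction type is the enantioselective tandem cyclopropanation/Cope (formal 4+3) of siloxyvinyldiazoacetates with 1-vinyl-2-methylcycloalkenes, where the ring terminus likewise becomes quaternary. The seven-membered ring (C1, C5–C10) is thus closed by sigmatropic ring expansion of the three-membered ring through the obligatory boat transition state and not by end-to-end cyclisation, with C7–C8 kept from the cyclopropanation and C1–C10 made in the Cope step. The only surviving stereocentre, C1, is catalyst-controlled: the chiral pocket fixes C6 and C8 of 10, and the boat lets C10 reach only one face of C5=C1, so the cyclopropane chirality is relayed to (R)-C1. The step needs site selectivity (vinyl over the tetrasubstituted ring alkene, secured by sterics), cis diastereoselectivity (inherent to donor/acceptor carbenoids) and chemoselectivity over the dioxolane C–H and O sites (secured by the faster reaction at the diene terminus under slow addition). The final warming is planned because the C1 methyl is the Z substituent that must tuck under the boat, which slows the rearrangement.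

Step 7
Reactants: 11 methyl (1R)-4,4-ethylenedioxy-1-methyl-9-(tert-butyldimethylsilyloxy)hydroazula-5,8-diene-8-carboxylate
Product: 13 methyl 4,4-ethylenedioxy-6α-hydroxy-1β-methyl-9-(tert-butyldimethylsilyloxy)-5αH-hydroazul-8-ene-8-carboxylate, via C6α-alkylborane 12 (not isolated)
Conditions: BH3·THF, THF, 0 °C → rt; then NaBO3·4H2O, THF/H2O, rt
Reagents that add atoms: sodium perborate, [Na+].[Na+].O[B-]1(O)OO[B-](O)(O)OO1; borane–THF, [BH3-][O+]1CCCC1 (boron is in 12 only)
Why: Hydroboration–oxidation: borane adds syn to the only unpolarised alkene with boron on the less substituted C6 and from the α face, because in the boat of the cyclohepta-1,4-diene the C1 methyl stands perpendicular over the β face of C5=C6, so H5α and (after oxidation with retention) O6α are set together while the tetrasubstituted push–pull C8=C9 alkene stays inert.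

Step 8
Reactants: 13 methyl 4,4-ethylenedioxy-6α-hydroxy-1β-methyl-9-(tert-butyldimethylsilyloxy)-5αH-hydroazul-8-ene-8-carboxylate
Product: 14 methyl 4,4-ethylenedioxy-1β-methyl-6α,9-bis(tert-butyldimethylsilyloxy)-5αH-hydroazul-8-ene-8-carboxylate
Conditions: TBSCl, imidazole, DMF, rt → 40 °C
Reagents that add atoms: tert-butyldimethylsilyl chloride, CC(C)(C)[Si](C)(C)Cl
Why: Imidazole-promoted silylation masks the C6 carbinol for the fluoride, hydride and mesylation steps that follow.

Step 9
Reactants: 14 methyl 4,4-ethylenedioxy-1β-methyl-6α,9-bis(tert-butyldimethylsilyloxy)-5αH-hydroazul-8-ene-8-carboxylate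
Product: 15 methyl 4,4-ethylenedioxy-1β-methyl-6α-(tert-butyldimethylsilyloxy)-9-(trifluoromethylsulfonyloxy)-5αH-hydroazul-8-ene-8-carboxylate
Conditions: CsF, PhNTf2, DME, rt
Reagents that add atoms: N-phenylbis(trifluoromethanesulfonimide), O=S(=O)(N(c1ccccc1)S(=O)(=O)C(F)(F)F)C(F)(F)F
Why: Silyl enol ether to enol triflate exchange: fluoride cleaves only the much more labile vinylogous silyl ester, and the β-keto ester enolate is O-triflated in situ, so conjugation with the ester fixes the double bond at C8=C9.

Step 10
Reactants: 15 methyl 4,4-ethylenedioxy-1β-methyl-6α-(tert-butyldimethylsilyloxy)-9-(trifluoromethylsulfonyloxy)-5αH-hydroazul-8-ene-8-carboxylate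
Product: 16 methyl 4,4-ethylenedioxy-1β-methyl-6α-(tert-butyldimethylsilyloxy)-5αH-hydroazul-8-ene-8-carboxylate
Conditions: Pd(OAc)2 (5 mol %), PPh3, HCO2H, Et3N, DMF, 60 °C
Reagents that add atoms: none
Why: Palladium-catalysed formate reduction of the enol triflate (oxidative addition, decarboxylation of formate, reductive elimination) replaces C9–OTf by C9–H without moving the alkene.

Step 11
Reactants: 16 methyl 4,4-ethylenedioxy-1β-methyl-6α-(tert-butyldimethylsilyloxy)-5αH-hydroazul-8-ene-8-carboxylate
Product: 17 4,4-ethylenedioxy-8-(hydroxymethyl)-1β-methyl-6α-(tert-butyldimethylsilyloxy)-5αH-hydroazul-8-ene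
Conditions: DIBAL-H, CH2Cl2, −78 °C; Rochelle salt work-up
Reagents that add atoms: none
Why: DIBAL-H 1,2-reduction of the enoate gives the allylic alcohol, so the former ester carbon becomes the future C8 methyl carbon.

Step 12
Reactants: 17 4,4-ethylenedioxy-8-(hydroxymethyl)-1β-methyl-6α-(tert-butyldimethylsilyloxy)-5αH-hydroazul-8-ene
Product: 19 4,4-ethylenedioxy-1β,8-dimethyl-6α-(tert-butyldimethylsilyloxy)-5αH-hydroazul-8-ene, via allylic mesylate 18 (not isolated)
Conditions: MsCl, Et3N, THF, −30 °C; then LiBHEt3, −30 → 0 °C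
Reagents that add atoms: methanesulfonyl chloride, CS(=O)(=O)Cl (its atoms are in 18 only)
Why: Mesylation followed by SN2 hydride displacement with Super-Hydride at the open primary allylic carbon, rather than SN2′ at C9 beside neopentyl C10, gives the C8 methyl with the 8-ene in place.

Step 13
Reactants: 19 4,4-ethylenedioxy-1β,8-dimethyl-6α-(tert-butyldimethylsilyloxy)-5αH-hydroazul-8-ene
Product: 20 6α-hydroxy-1β,8-dimethyl-5αH-hydroazul-8-en-4-one
Conditions: 1 M aq HCl/THF (1:4), 0 °C → rt
Reagents that add atoms: water, O
Why: Acid hydrolysis of the dioxolane and of the silyl ether should both be much faster than acid-catalysed enolisation of the freed cyclopentanone, so the C5 configuration and the β-hydroxy ketone should survive.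

Step 14
Reactants: 20 6α-hydroxy-1β,8-dimethyl-5αH-hydroazul-8-en-4-one
Product: 21 dauc-8-ene-4β,6α-diol (jaeschkeanadiol)
Conditions: i-PrLi, anhydrous CeCl3 (each about 4 equiv), THF, −78 °C; aq NH4Cl
Reagents that add atoms: isopropyllithium, [Li]C(C)C
Why: Organocerium 1,2-addition: the weakly basic reagent first forms the C6 alkoxide and then attacks the C4 carbonyl of the trans-fused ketone from the α face, anti to the axial C1 methyl, which sets the 4β-hydroxy-4α-isopropyl centre.

Step 15
Reactants: 21 dauc-8-ene-4β,6α-diol (jaeschkeanadiol); 22 4-(benzyloxy)benzoic acid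
Product: 23 4β-hydroxydauc-8-en-6α-yl 4-(benzyloxy)benzoate
Conditions: DCC, DMAP (cat.), CH2Cl2, rt
Reagents that add atoms: none
Why: Steglich esterification acylates the secondary C6 hydroxyl, while the tertiary C4 hydroxyl is too hindered to react.

Step 16
Reactants: 23 4β-hydroxydauc-8-en-6α-yl 4-(benzyloxy)benzoate
Product: 24 8α,9α-epoxy-4β-hydroxydaucan-6α-yl 4-(benzyloxy)benzoate
Conditions: m-CPBA, CH2Cl2, 0 °C
Reagents that add atoms: 3-chloroperoxybenzoic acid, O=C(OO)c1cccc(Cl)c1
Why: Prilezhaev epoxidation of the only alkene should come from the exo α face of the cycloheptene chair, since the axial C1 methyl and H6β cover the β face, and this sets O9α.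

Step 17
Reactants: 24 8α,9α-epoxy-4β-hydroxydaucan-6α-yl 4-(benzyloxy)benzoate
Product: 25 4β,8β,9α-trihydroxydaucan-6α-yl 4-(benzyloxy)benzoate
Conditions: HClO4 (cat.), THF/H2O (3:1), 0 °C → rt
Reagents that add atoms: water, O
Why: Acid-catalysed epoxide hydrolysis: water attacks the protonated oxirane at tertiary C8, which carries most of the positive charge, from the β face with inversion, giving the trans 8β,9α-diol with the C8 methyl α.

Step 18
Reactants: 25 4β,8β,9α-trihydroxydaucan-6α-yl 4-(benzyloxy)benzoate
Product: 26 4β,8β,9α-trihydroxydaucan-6α-yl 4-hydroxybenzoate (CNP0197754.1)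
Conditions: H2 (1 atm), 10 % Pd/C, EtOAc, rt
Reagents that add atoms: none
Why: Hydrogenolysis of the benzyl aryl ether frees the phenol and touches neither the alkyl benzoate nor the carbinols.

## Compound list
1 | 3-methylcyclopent-2-en-1-one | CC1=CC(=O)CC1 | starting material
2 | trans-2,3-dibromo-3-methylcyclopentanone (racemic) | CC1(Br)CCC(=O)C1Br | intermediate
3 | 2-bromo-3-methylcyclopent-2-en-1-one | CC1=C(Br)C(=O)CC1 | intermediate
4 | 6-bromo-7-methyl-1,4-dioxaspiro[4.4]non-6-ene | BrC1=C(C)CCC12OCCO2 | intermediate
5 | vinylboronic acid pinacol ester | C=CB1OC(C)(C)C(C)(C)O1 | starting material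
6 | 7-methyl-6-vinyl-1,4-dioxaspiro[4.4]non-6-ene (C4 ketal diene) | C=CC1=C(C)CCC12OCCO2 | intermediate
7 | methyl acetoacetate | COC(=O)CC(C)=O | starting material
8 | methyl 2-diazo-3-oxobutanoate | COC(=O)C(=[N+]=[N-])C(C)=O | intermediate
9 | methyl 3-(tert-butyldimethylsilyloxy)-2-diazobut-3-enoate | C=C(O[Si](C)(C)C(C)(C)C)C(=[N+]=[N-])C(=O)OC | intermediate
10 | methyl (1R,2S)-1-[1-(tert-butyldimethylsilyloxy)vinyl]-2-(7-methyl-1,4-dioxaspiro[4.4]non-6-en-6-yl)cyclopropane-1-carboxylate (cis-divinylcyclopropane of C8, C6, C7) | COC(=O)[C@]1(C(=C)O[Si](C)(C)C(C)(C)C)C[C@H]1C2=C(C)CCC23OCCO3 | intermediate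
11 | (1R)-hydroazuladiene: C4 ketal, 5-ene, C8 CO2Me, C9 OTBS enol ether | C12(OCCO1)CC[C@]3(C)CC(O[Si](C)(C)C(C)(C)C)=C(C(=O)OC)CC=C23 | intermediate
12 | C6α-BH2, H5α adduct of 11 | C12(OCCO1)CC[C@]3(C)CC(O[Si](C)(C)C(C)(C)C)=C(C(=O)OC)C[C@H](B)[C@@H]23 | intermediate
13 | 6α-alcohol, H5α (trans-fused), C4 ketal, C8 CO2Me, C9 OTBS | C12(OCCO1)CC[C@]3(C)CC(O[Si](C)(C)C(C)(C)C)=C(C(=O)OC)C[C@H](O)[C@@H]23 | intermediate
14 | 6α-OTBS ether of 13 | C12(OCCO1)CC[C@]3(C)CC(O[Si](C)(C)C(C)(C)C)=C(C(=O)OC)C[C@H](O[Si](C)(C)C(C)(C)C)[C@@H]23 | intermediate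
15 | C9 enol triflate | C12(OCCO1)CC[C@]3(C)CC(OS(=O)(=O)C(F)(F)F)=C(C(=O)OC)C[C@H](O[Si](C)(C)C(C)(C)C)[C@@H]23 | intermediate
16 | 8-ene-8-carboxylate | C12(OCCO1)CC[C@]3(C)CC=C(C(=O)OC)C[C@H](O[Si](C)(C)C(C)(C)C)[C@@H]23 | intermediate
17 | 8-(hydroxymethyl)-8-ene | C12(OCCO1)CC[C@]3(C)CC=C(CO)C[C@H](O[Si](C)(C)C(C)(C)C)[C@@H]23 | intermediate
18 | allylic mesylate of 17 | C12(OCCO1)CC[C@]3(C)CC=C(COS(C)(=O)=O)C[C@H](O[Si](C)(C)C(C)(C)C)[C@@H]23 | intermediate
19 | 1β,8-dimethyl-8-ene, C4 ketal, 6α-OTBS | C12(OCCO1)CC[C@]3(C)CC=C(C)C[C@H](O[Si](C)(C)C(C)(C)C)[C@@H]23 | intermediate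
20 | 6α-hydroxy-1β,8-dimethyl-5αH-hydroazul-8-en-4-one | O=C1CC[C@]2(C)CC=C(C)C[C@H](O)[C@@H]12 | intermediate
21 | dauc-8-ene-4β,6α-diol (jaeschkeanadiol) | CC(C)[C@]1(O)CC[C@]2(C)CC=C(C)C[C@H](O)[C@H]21 | intermediate
22 | 4-(benzyloxy)benzoic acid | O=C(O)c1ccc(OCc2ccccc2)cc1 | starting material
23 | 4β-hydroxydauc-8-en-6α-yl 4-(benzyloxy)benzoate | CC(C)[C@]1(O)CC[C@]2(C)CC=C(C)C[C@H](OC(=O)c3ccc(OCc4ccccc4)cc3)[C@H]21 | intermediate
24 | 8α,9α-epoxide of 23 | CC(C)[C@]1(O)CC[C@]2(C)C[C@@H]3O[C@]3(C)C[C@H](OC(=O)c4ccc(OCc5ccccc5)cc4)[C@H]21 | intermediate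
25 | 8β,9α-diol, phenol still benzylated | CC(C)[C@]1(O)CC[C@]2(C)C[C@H](O)[C@@](C)(O)C[C@H](OC(=O)c3ccc(OCc4ccccc4)cc3)[C@H]21 | intermediate
26 | (1R,4R,5S,6S,8S,9S)-4β,8β,9α-trihydroxydaucan-6α-yl 4-hydroxybenzoate, CNP0197754.1 | CC(C)[C@]1(O)CC[C@]2(C)C[C@H](O)[C@@](C)(O)C[C@H](OC(=O)c3ccc(O)cc3)[C@H]21 | target

## Count and risks
Total steps: 18. Longest linear sequence: 16 (steps 1–3 and 6–18, from 1 to 26). Compound 9 is made in two side steps, and 5 and 22 are bought.

**Step 6 (key step).**
- What may go wrong: the carbenoid could be consumed before it finds the hindered, twisted vinyl group. The competing processes are dimerisation, electrocyclisation of the vinyldiazo compound, and attack on the dioxolane. Enantiofacial discrimination may erode, or the rearrangement may stall because the Z methyl must enter the boat.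
- Fallback: separate carbene transfer from formation of the second vinyl arm. The fallback sets out from 6 and 8. A chiral cobalt(II)–porphyrin metalloradical cyclopropanation with the sturdier keto-diazoester would give methyl (1R,2S)-1-acetyl-2-(7-methyl-1,4-dioxaspiro[4.4]non-6-en-6-yl)cyclopropane-1-carboxylate F1, and the isomer with acetyl cis to the cyclopentenyl group is separated. Soft enolisation of its acetyl group (TBSOTf, Et3N) would create the siloxyvinyl arm, that is 10. Heating 10 in toluene would rearrange it to 11, where the route is rejoined.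

**Step 7.**
- What may go wrong: facial selectivity could be poor, since the concave α face looks towards the C8=C9 unit. Borane may attack the push–pull alkene or the ester, or the enol silyl group may be lost in the oxidative work-up.
- Fallback: postpone C5/C6 until the C4 carbonyl can polarise the alkene. The fallback sets out from 11 and runs the chemistry of steps 9–12 in the 5-ene series.
  - CsF/PhNTf2 would give the 5-ene enol triflate F2.
  - Pd/formate would give the 5,8-dienoate F3.
  - DIBAL-H would give the 5,8-dienyl carbinol F4.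
  - Mesylation (5,8-dienyl mesylate F5, taken on directly) and LiBHEt3 would give the 1,8-dimethyl-5,8-diene ketal F6.
  - PPTS in wet acetone would free the allylic ketal to the 5,8-dien-4-one F7.
  - Copper-catalysed conjugate borylation (CuCl, NaOt-Bu, B2pin2, MeOH) is chemoselective for the enone. A Josiphos-type ligand would be chosen to deliver boron to the α face of C6. This would give the 6α-boryl ketone F8, whose C5 centre, now α to the ketone, is equilibrated with DBU towards the trans-fused isomer.
  - NaBO3 oxidation with retention would give 20, where the route is rejoined.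

**Step 14.**
- What may go wrong: enolisation could outrun addition of the branched sp3 nucleophile to the hindered carbonyl, with epimerisation at C5 or retro-aldol opening. β-Hydride reduction could also outrun it.
- Fallback: bring in the three carbons as a flatter sp2 nucleophile that cannot transfer hydride. The fallback sets out from 20. Isopropenylmagnesium bromide with LaCl3·2LiCl would add from the α face to give the 4α-isopropenyl-4β,6α-diol F9. The 1,1-disubstituted alkene would then be saturated selectively beside the trisubstituted 8-ene with Wilkinson's catalyst and H2. This gives 21, where the route is rejoined.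

## Further compounds
F1 | step 6 | methyl (1R,2S)-1-acetyl-2-(7-methyl-1,4-dioxaspiro[4.4]non-6-en-6-yl)cyclopropane-1-carboxylate | COC(=O)[C@]1(C(C)=O)C[C@H]1C2=C(C)CCC23OCCO3
F2 | step 7 | 5-ene enol triflate (C4 ketal, C8 CO2Me, C9 OTf) | C12(OCCO1)CC[C@]3(C)CC(OS(=O)(=O)C(F)(F)F)=C(C(=O)OC)CC=C23
F3 | step 7 | 5,8-dienoate (C4 ketal, C8 CO2Me) | C12(OCCO1)CC[C@]3(C)CC=C(C(=O)OC)CC=C23
F4 | step 7 | 5,8-dienyl carbinol (C8 CH2OH) | C12(OCCO1)CC[C@]3(C)CC=C(CO)CC=C23
F5 | step 7 | 5,8-dienyl mesylate | C12(OCCO1)CC[C@]3(C)CC=C(COS(C)(=O)=O)CC=C23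
F6 | step 7 | 1,8-dimethyl-5,8-diene ketal | C12(OCCO1)CC[C@]3(C)CC=C(C)CC=C23
F7 | step 7 | (1R)-1,8-dimethylhydroazula-5,8-dien-4-one | O=C1CC[C@]2(C)CC=C(C)CC=C12
F8 | step 7 | 6α-(pinacolboryl)-1β,8-dimethyl-5αH-hydroazul-8-en-4-one | O=C1CC[C@]2(C)CC=C(C)C[C@H](B3OC(C)(C)C(C)(C)O3)[C@@H]12
F9 | step 14 | 4α-isopropenyl-1β,8-dimethyl-5αH-hydroazul-8-ene-4β,6α-diol | CC(=C)[C@]1(O)CC[C@]2(C)CC=C(C)C[C@H](O)[C@H]21
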